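## Structural features

Sophoraflavanone A is a flavanone in which ring A, a phloroglucinol-type benzene ring, is fused through C4a–C8a to the dihydropyranone ring C, and ring C carries the 4-hydroxyphenyl ring B on C2. Ring A bears hydroxyl groups on C5 and C7 and a geranyl chain on C8, between O1 and the C7 hydroxyl. C2, of S configuration, is the only stereocentre, so no neighbouring centre can relay its configuration and it must come from a chiral reagent or catalyst. It is a benzylic ether carbon β to the C4 ketone and para to the ring B oxygen, so its configuration is lost by reversible opening of ring C to the 2'-hydroxychalcone whenever phenoxides are present, and more slowly under strong acid. The two trisubstituted alkenes exclude hydrogenolysis and are at risk with protic or Lewis acids (cyclisation onto the C7 oxygen, addition of solvent), and the electron-rich ring A is easily oxidised. The real difficulties are therefore the enantioselective creation of C2, the placing of the geranyl group at C8 and not at C6, and protecting groups that come off without acid and without free base. The key step exploits that C4 is an aryl ketone carbon on C4a and C2 an ether methine on O1: a formyl group on C4a and a 1-arylvinyl group on O1 (C2=C3) contain every atom of ring C, and adding the formyl C–H across the alkene forms C3–C4 and C2–H together. Because that precursor is a latent flavylium ion (any electrophilic activation of the benzylic carbon beside the enol ether can be trapped by C3 and aromatise to the 2-arylbenzopyrylium), the route uses silyl ethers on all three phenols in place of acetal-type ethers and reveals the aldehyde by oxidation, not by acetal hydrolysis, so that no acid is needed once the enol ether exists.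

## Logic of the disconnections

14 to 13. The three phenolic O–H bonds are traced back to O–Si bonds. The last step has to spare C2 and both alkenes; aryl silyl ethers fall to buffered fluoride at or below room temperature, whereas acetal-type ethers would need acid. Nothing is gained in skeleton. The forward step demands a buffered fluoride source so that no phenoxide persists.

13 to 12. C3–C4 and the C2–H bond are cut, which opens ring C and removes the only stereocentre; what remains is an achiral benzaldehyde whose ortho oxygen carries the C2=C3 alkene. This is the largest simplification of the route: one ring, one skeletal bond and the stereocentre are exchanged for a formyl group and a 1,1-disubstituted alkene. The forward step must be an enantioselective intramolecular hydroacylation in the 6-endo sense, faster than decarbonylation and in a medium free of acid.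

12 to 11. The formyl C=O is taken back to the primary benzylic alcohol. The aldehyde cannot coexist with Cp2Ti=CH2, the methylenating species of the stage before, and cannot be released from an acetal next to the enol ether, but an alcohol can be oxidised on a neutral solid oxidant. The demand is an oxidation that never passes through a benzylic cation.

11 to 9. The terminal carbon C3 is cut from C2, so that the C=CH2 bond becomes the C=O bond of an aryl ester, and the benzylic O–H returns to a labile O–Si bond; 10 is the unisolated link. The enol ether is thereby reduced to an ester, which is trivially made. The forward steps demand a carbonyl methylenation that is neither acidic nor basic and leaves the geranyl alkenes alone, then a cleavage that tells an unhindered alkyl silyl ether from three bulky aryl silyl ethers.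

9 to 8. The benzylic C–H and O–Si bonds are cut, returning the aldehyde. Masking is placed after esterification because a salicyl alcohol with a free phenol would be a quinone methide precursor. It has to be a hydrosilylation, because a free benzylic alkoxide would pull the aroyl group over from the phenol oxygen.

8 to 4 and 7. The ester C–O bond between the aroyl carbon (future C2) and the phenol oxygen (future O1) is cut. This is the convergent cut: it separates the ring A half, with the geranyl group and C4, from the ring B half with C2. The forward step must acylate a hindered, hydrogen-bonded phenol without a base that strips aryl silyl groups.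

7 to 5. The aryl O–Si bond is cut; 6 is the unisolated doubly silylated form. The demand is selective hydrolysis of a silyl ester beside an aryl silyl ether.

4 to 3. Two O–Si bonds are cut. The demand is regioselectivity: the hydroxyl between the formyl and geranyl groups must stay free because it becomes O1, and this is what fixes the geranyl group at C8.

3 to 1 and 2. The bond between the ring carbon (future C8) and C1 of the geranyl chain is cut. Because 1 is symmetric, its two ring CH positions are equivalent, so mono-C-alkylation has no regiochemical issue; doing it before any protection avoids a choice between the position next to the free hydroxyl and the one between two ethers. The demand is C- over O-alkylation and mono- over dialkylation, with the 2E alkene retained.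

## Other disconnections considered

Alternative 1: The cut goes through O1–C8a and C4–C4a and leaves ring C open. An aryne spanning C4a–C8a, released by fluoride from 2-geranyl-3,5-bis(methoxymethoxy)-6-(trimethylsilyl)phenyl trifluoromethanesulfonate A3, would be attacked at C8a by the carboxylate oxygen of (3R)-3-(tert-butyldimethylsilyloxy)-3-[4-(methoxymethoxy)phenyl]propanoic acid A2. The aryl anion at C4a would then take the acyl group from oxygen, giving the ortho-hydroxyaryl ketone (3R)-3-(tert-butyldimethylsilyloxy)-1-[3-geranyl-2-hydroxy-4,6-bis(methoxymethoxy)phenyl]-3-[4-(methoxymethoxy)phenyl]propan-1-one A1. Desilylation of A1 and Mitsunobu etherification with inversion would close O1–C2 to (2S)-8-geranyl-5,7-bis(methoxymethoxy)-2-[4-(methoxymethoxy)phenyl]chroman-4-one A4.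
- In its favour: the plan is convergent, and the C5 alkoxy group should steer the nucleophile to the distal aryne carbon C8a. The stereocentre of A2 comes from well-established asymmetric reduction or aldol chemistry, so the origin of C2 is better secured than in the chosen plan.
- Against it: A3 is a hexasubstituted arene with a long linear preparation. Insertion into an acid C–O bond is documented for simple acids at temperatures where a β-silyloxy acid such as A2 can eliminate, and plain O-arylation competes. Mitsunobu closure of the carbinol derived from A1, a benzylic alcohol with a para alkoxy group, has SN1 character and chalcone formation as competitor. The acetal ethers of A4 finally need acid beside the geranyl chain.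
- Comparison: on structure, the stereocentre is made early and must survive two steps that can erode it, whereas the chosen plan creates it in the ring-forming step. On mechanism, the aryne step to A1 has closer precedent than the chosen key step, but for much simpler partners. On step economy it is clearly longer (about fifteen steps against nine).

Alternative 2: The cut removes C4a–C4, C4–C3 and O1–C2 together. 2-Geranyl-6-iodo-3,5-bis(methoxymethoxy)phenol A6, carbon monoxide and 1-ethynyl-4-(methoxymethoxy)benzene A7 would combine under PdCl2(PPh3)2 and an amine to an alkynone, which would close 6-endo through the phenol to the flavone 8-geranyl-5,7-bis(methoxymethoxy)-2-[4-(methoxymethoxy)phenyl]chromen-4-one A5.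
- In its favour: it is the most convergent assembly, each event is well documented for flavones, the alkyne A7 is a simple compound, and there is no masked aldehyde and no latent flavylium ion. For building the skeleton it is the equal of the chosen plan or better: one step, three bonds, known chemistry.
- Against it: A5 is flat, so C2 would still have to be set by an enantioselective 1,4-reduction of a 2-arylchromone to A4 in the presence of two trisubstituted alkenes. The β-carbon is a deactivated vinylogous ester, and hydrogenation catalysts also threaten the ketone and the alkenes. The 5-exo closure to an aurone competes, and the iodide of A6 has to be placed regioselectively between a free hydroxyl and an acetal ether.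
- Comparison: the alternative defers the real problem, whereas the chosen plan solves ring and stereocentre in one step. On mechanism every step is known but the reduction is not dependable. The step count is similar up to A5, then at least one uncertain step more, plus an acidic deprotection.

Alternative 3: The cut is C2–C3. A chiral dirhodium tetracarboxylate such as Rh2(DOSP)4 (whichever enantiomer gives (2S)-A8) would decompose 2-diazo-1-[2-{[4-(tert-butyldimethylsilyloxy)phenyl]methoxy}-4,6-bis(tert-butyldimethylsilyloxy)-3-geranylphenyl]ethan-1-one A9, and the carbene would insert into a benzylic C–H bond of the ortho benzyl ether, closing the six-membered ring. This would give (2S)-5,7-bis(tert-butyldimethylsilyloxy)-2-[4-(tert-butyldimethylsilyloxy)phenyl]-8-geranylchroman-4-one A8, the tert-butyldimethylsilyl analogue of 13.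
- In its favour: like the chosen plan it closes ring C and sets C2 in one catalytic step, at a C–H bond activated by oxygen and an aryl group. Chromanones have been made by this type of insertion with chiral dirhodium carboxylates, so its precedent for ring size and bond type is better than that of the chosen key step. The end game from A8, one buffered fluoride step, is equal.
- Against it: a terminal diazoketone gives an acceptor-only carbene of low selectivity. The ether oxygen next to the target C–H bond can be attacked to a five-membered oxonium ylide that rearranges by benzyl shift to a 2-benzylbenzofuran-3-one. The electron-rich geranyl alkenes invite cyclopropanation, and enantioselectivities of such carbenes are usually modest. A9 requires an acid chloride beside aryl silyl ethers and diazomethane.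
- Comparison: on structure, a free carbene tolerates the two alkenes far less than an acyl rhodium hydride that reaches only a chelating alkene. On mechanism, both plans rely on catalyst control at C2. Step economy is about equal, with added handling hazards for A9.

Key step: step 8

Assumption: geranyl means (2E)-3,7-dimethylocta-2,6-dien-1-yl throughout; the sense of induction of the bisphosphine in step 8 cannot be predicted from a close analogue, so the ligand enantiomer that delivers (2S)-13 is to be identified with a model substrate.

Remark: C2 keeps the descriptor S from 13 to 14 because the order O1 > C1' > C3 > H does not depend on the phenol protecting groups.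

## Route

Step 1
Reactants: 1 2,4,6-trihydroxybenzaldehyde; 2 geranyl bromide
Product: 3 3-geranyl-2,4,6-trihydroxybenzaldehyde
Conditions: DBU (1.0 equiv), 2 (0.8 equiv, slow addition), THF, 0 °C to rt
Reagents that add atoms: none
Why: C-alkylation of a phloroglucinol-type phenoxide, whose C-alkylated dienone tautomerises back to the arene; 1 is symmetric, so mono-C-geranylation gives a single regioisomer, and SN2 at the primary allylic bromide keeps the 2E geometry. Using 2 as the limiting reagent should hold back O-alkylation and double alkylation, whose products are removed by chromatography.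

Step 2
Reactants: 3 3-geranyl-2,4,6-trihydroxybenzaldehyde
Product: 4 3-geranyl-2-hydroxy-4,6-bis(triisopropylsilyloxy)benzaldehyde
Conditions: TIPSCl (2.2 equiv), imidazole, DMF, 0 °C to rt
Reagents that add atoms: chlorotriisopropylsilane, CC(C)[Si](Cl)(C(C)C)C(C)C
Why: Silylation of phenols: the 4-OH (para to the formyl group, most acidic, not hydrogen-bonded) and the less hindered 6-OH should react, while the 2-OH is shielded by the geranyl group and chelated to the formyl oxygen. This is the sense of selectivity expected for bis-protection of 3-alkyl acylphloroglucinols, in which the chelated, flanked hydroxyl stays free, and the bulky silyl group should sharpen it.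

Step 3
Reactants: 5 4-hydroxybenzoic acid
Product: 7 4-(triisopropylsilyloxy)benzoic acid, via silyl ester 6 (not isolated)
Conditions: TIPSCl (2.2 equiv), imidazole, DMF, rt; then K2CO3, MeOH–THF–H2O, rt; HCl to pH 4
Reagents that add atoms: chlorotriisopropylsilane, CC(C)[Si](Cl)(C(C)C)C(C)C
Why: Exhaustive silylation followed by selective hydrolysis: a silyl ester is far more labile to aqueous carbonate than an aryl triisopropylsilyl ether, so only the ester should be cleaved.

Step 4
Reactants: 4 3-geranyl-2-hydroxy-4,6-bis(triisopropylsilyloxy)benzaldehyde; 7 4-(triisopropylsilyloxy)benzoic acid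
Product: 8 2-formyl-6-geranyl-3,5-bis(triisopropylsilyloxy)phenyl 4-(triisopropylsilyloxy)benzoate
Conditions: EDC·HCl (1.5 equiv), DMAP (0.2 equiv), CH2Cl2, 0 °C to rt
Reagents that add atoms: none
Why: Steglich esterification: the acylpyridinium ion formed from the O-acylisourea should acylate the only free phenol, and no base strong enough to cleave aryl silyl ethers is present.

Step 5
Reactants: 8 2-formyl-6-geranyl-3,5-bis(triisopropylsilyloxy)phenyl 4-(triisopropylsilyloxy)benzoate
Product: 9 2-[(dimethylphenylsilyloxy)methyl]-6-geranyl-3,5-bis(triisopropylsilyloxy)phenyl 4-(triisopropylsilyloxy)benzoate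
Conditions: PhMe2SiH (1.5 equiv), [(Ph3P)CuH]6 (2 mol %), toluene, rt
Reagents that add atoms: dimethylphenylsilane, C[SiH](C)c1ccccc1
Why: Hydrosilylation of an aldehyde catalysed by [(Ph3P)CuH]6 (1,2-addition of Cu–H, then σ-bond metathesis of the copper alkoxide with the silane) should turn the formyl group directly into the silyl ether, so that no long-lived benzylic alkoxide is left to take the neighbouring aroyl group by O-to-O acyl shift. Aryl esters, trisubstituted alkenes and silyl ethers are inert to this catalyst.

Step 6
Reactants: 9 2-[(dimethylphenylsilyloxy)methyl]-6-geranyl-3,5-bis(triisopropylsilyloxy)phenyl 4-(triisopropylsilyloxy)benzoate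
Product: 11 {3-geranyl-4,6-bis(triisopropylsilyloxy)-2-[1-(4-triisopropylsilyloxyphenyl)vinyloxy]phenyl}methanol, via silyl-protected enol ether 10 (not isolated)
Conditions: Cp2TiMe2 (3 equiv), toluene, 70 °C, dark; filtration through basic alumina; then K2CO3 (0.2 equiv), MeOH–THF, 0 °C
Reagents that add atoms: dimethyltitanocene (Cp2TiMe2), C[Ti](C)(C1C=CC=C1)C1C=CC=C1
Why: Petasis methylenation: Cp2TiMe2 loses methane on heating to Cp2Ti=CH2, which adds to the ester carbonyl and cycloreverts to the 1-arylvinyl aryl ether and titanocene oxide; the reagent is neither acidic nor basic and the trisubstituted alkenes are too hindered to react. Catalytic carbonate in methanol should then cleave only the unhindered dimethylphenylsilyl ether, which is about as labile as a trimethylsilyl ether, and leave the aryl triisopropylsilyl ethers and the enol ether.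

Step 7
Reactants: 11 {3-geranyl-4,6-bis(triisopropylsilyloxy)-2-[1-(4-triisopropylsilyloxyphenyl)vinyloxy]phenyl}methanol
Product: 12 3-geranyl-4,6-bis(triisopropylsilyloxy)-2-{1-[4-(triisopropylsilyloxy)phenyl]vinyloxy}benzaldehyde
Conditions: activated MnO2 (excess), NaHCO3, CH2Cl2, rt; product kept cold over a trace of Et3N and used at once
Reagents that add atoms: none
Why: Manganese dioxide oxidation of an electron-rich benzylic alcohol takes place on the solid surface without acid and without a benzylic cation or oxocarbenium ion, which matters because such an ion would be trapped by the enol ether carbon and end as the flavylium salt.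

Step 8
Reactants: 12 3-geranyl-4,6-bis(triisopropylsilyloxy)-2-{1-[4-(triisopropylsilyloxy)phenyl]vinyloxy}benzaldehyde
Product: 13 (2S)-8-geranyl-5,7-bis(triisopropylsilyloxy)-2-[4-(triisopropylsilyloxy)phenyl]chroman-4-one
Conditions: [Rh(cod)Cl]2 (5 mol %), DTBM-SEGPHOS (11 mol %, the enantiomer that gives the 2S ketone), AgBF4 (10 mol %), ClCH2CH2Cl, rt, AgCl filtered off; then 12, 40 °C
Reagents that add atoms: none
Why: Proposed new method: a cationic monovalent rhodium bisphosphine complex should add oxidatively into the formyl C–H bond of 12 to give an acyl hydride of trivalent rhodium held by the neighbouring vinyl ether (first through oxygen, then through the alkene), which slows decarbonylation; the hydride then migrates to the aryl-bearing alkene carbon C2, leaving rhodium on the CH2 terminus in a seven-membered acyl alkyl rhodacycle, and reductive elimination forms C3–C4. The closest known reaction type is the rhodium–bisphosphine enantioselective intramolecular hydroacylation of 1,1-disubstituted alkenes in 2-(1-substituted vinyl)benzaldehydes to 3-substituted indanones, together with ether-chelation-assisted hydroacylations that give benzo-fused seven- and eight-membered oxacycles; an oxygen-tethered 1-arylvinyl ether closing to a six-membered ketone has not been shown. Ring C closes in a formal 6-endo-trig mode, both alkene carbons ending in the ring. The C2 stereocentre is created when hydride is delivered to one enantiotopic face of the alkene, chosen by the chiral pocket of the bisphosphine (catalyst control, the substrate having no other stereocentre); if insertion is reversible, the choice is made at reductive elimination from the diastereomeric rhodacycles. The step needs regioselectivity for acyl transfer to the CH2 terminus over the five-membered mode that would give a 2-aryl-2-methylbenzofuran-3-one; the substrate secures this because the other insertion would put rhodium on a fully substituted, oxygen-bearing benzylic carbon and require reductive elimination to a quaternary centre, and because hydride addition to the oxocarbenium-like C2 is polarity-matched. It also needs chemoselectivity: the two geranyl alkenes are trisubstituted, remote and not reachable in a small rhodacycle, and the bulky, non-coordinating silyloxy group on the other side of the formyl group leaves only the vinyl ether side to bind rhodium. The halide-free, filtered catalyst solution keeps silver salts and protic acid away from the latent flavylium system.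

Step 9
Reactants: 13 (2S)-8-geranyl-5,7-bis(triisopropylsilyloxy)-2-[4-(triisopropylsilyloxy)phenyl]chroman-4-one
Product: 14 sophoraflavanone A, (2S)-8-geranyl-5,7-dihydroxy-2-(4-hydroxyphenyl)chroman-4-one
Conditions: TBAF (4 equiv), AcOH (4 equiv), THF, 0 °C to rt
Reagents that add atoms: none
Why: Fluoride cleavage of aryl silyl ethers; acetic acid protonates each phenoxide as it forms, so the medium should never become basic enough for E1cB opening of ring C, the path by which C2 would racemise. No acid strong enough to attack the geranyl alkenes is present.

## Compound list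

1 | 2,4,6-trihydroxybenzaldehyde | O=Cc1c(O)cc(O)cc1O | starting material
2 | geranyl bromide, (2E)-1-bromo-3,7-dimethylocta-2,6-diene | CC(C)=CCC/C(C)=C/CBr | starting material
3 | 3-geranyl-2,4,6-trihydroxybenzaldehyde | CC(C)=CCC/C(C)=C/Cc1c(O)cc(O)c(C=O)c1O | intermediate
4 | 3-geranyl-2-hydroxy-4,6-bis(triisopropylsilyloxy)benzaldehyde | CC(C)=CCC/C(C)=C/Cc1c(O[Si](C(C)C)(C(C)C)C(C)C)cc(O[Si](C(C)C)(C(C)C)C(C)C)c(C=O)c1O | intermediate
5 | 4-hydroxybenzoic acid | O=C(O)c1ccc(O)cc1 | starting material
6 | triisopropylsilyl 4-(triisopropylsilyloxy)benzoate | CC(C)[Si](OC(=O)c1ccc(O[Si](C(C)C)(C(C)C)C(C)C)cc1)(C(C)C)C(C)C | intermediate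
7 | 4-(triisopropylsilyloxy)benzoic acid | O=C(O)c1ccc(O[Si](C(C)C)(C(C)C)C(C)C)cc1 | intermediate
8 | 2-formyl-6-geranyl-3,5-bis(triisopropylsilyloxy)phenyl 4-(triisopropylsilyloxy)benzoate | CC(C)=CCC/C(C)=C/Cc1c(O[Si](C(C)C)(C(C)C)C(C)C)cc(O[Si](C(C)C)(C(C)C)C(C)C)c(C=O)c1OC(=O)c1ccc(O[Si](C(C)C)(C(C)C)C(C)C)cc1 | intermediate
9 | 2-[(dimethylphenylsilyloxy)methyl]-6-geranyl-3,5-bis(triisopropylsilyloxy)phenyl 4-(triisopropylsilyloxy)benzoate | CC(C)=CCC/C(C)=C/Cc1c(O[Si](C(C)C)(C(C)C)C(C)C)cc(O[Si](C(C)C)(C(C)C)C(C)C)c(CO[Si](C)(C)c2ccccc2)c1OC(=O)c1ccc(O[Si](C(C)C)(C(C)C)C(C)C)cc1 | intermediate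
10 | {3-geranyl-4,6-bis(triisopropylsilyloxy)-2-[1-(4-triisopropylsilyloxyphenyl)vinyloxy]benzyloxy}dimethylphenylsilane | CC(C)=CCC/C(C)=C/Cc1c(O[Si](C(C)C)(C(C)C)C(C)C)cc(O[Si](C(C)C)(C(C)C)C(C)C)c(CO[Si](C)(C)c2ccccc2)c1OC(=C)c1ccc(O[Si](C(C)C)(C(C)C)C(C)C)cc1 | intermediate
11 | {3-geranyl-4,6-bis(triisopropylsilyloxy)-2-[1-(4-triisopropylsilyloxyphenyl)vinyloxy]phenyl}methanol | CC(C)=CCC/C(C)=C/Cc1c(O[Si](C(C)C)(C(C)C)C(C)C)cc(O[Si](C(C)C)(C(C)C)C(C)C)c(CO)c1OC(=C)c1ccc(O[Si](C(C)C)(C(C)C)C(C)C)cc1 | intermediate
12 | 3-geranyl-4,6-bis(triisopropylsilyloxy)-2-{1-[4-(triisopropylsilyloxy)phenyl]vinyloxy}benzaldehyde | CC(C)=CCC/C(C)=C/Cc1c(O[Si](C(C)C)(C(C)C)C(C)C)cc(O[Si](C(C)C)(C(C)C)C(C)C)c(C=O)c1OC(=C)c1ccc(O[Si](C(C)C)(C(C)C)C(C)C)cc1 | intermediate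
13 | (2S)-8-geranyl-5,7-bis(triisopropylsilyloxy)-2-[4-(triisopropylsilyloxy)phenyl]chroman-4-one | CC(C)=CCC/C(C)=C/Cc1c(O[Si](C(C)C)(C(C)C)C(C)C)cc(O[Si](C(C)C)(C(C)C)C(C)C)c2c1O[C@H](c1ccc(O[Si](C(C)C)(C(C)C)C(C)C)cc1)CC2=O | intermediate
14 | sophoraflavanone A, (2S)-8-geranyl-5,7-dihydroxy-2-(4-hydroxyphenyl)chroman-4-one | CC(C)=CCC/C(C)=C/Cc1c(O)cc(O)c2c1O[C@H](c1ccc(O)cc1)CC2=O | target

## Step count and least certain steps

Total step count: 9 (step 3 prepares the acid 7 for the convergent step 4).
Longest linear sequence: 8 steps (1, 2, 4, 5, 6, 7, 8, 9) from 1 to 14.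

Step 8 (key step, beyond known chemistry). The likely failures are:
- decarbonylation of the doubly ortho-substituted, electron-rich acyl rhodium hydride before the alkene inserts, ending the catalyst as a carbonyl complex;
- Lewis-acid-triggered attack of the enol ether on the activated formyl group, draining material into the flavylium manifold;
- acyl transfer in the five-membered mode;
- poor facial selectivity, because a 1-aryl-1-aryloxy alkene offers the ligand two flat, similar substituents.

The fallback uses known chemistry, sets out from 4 and comes back at 14. Addition of ethynylmagnesium bromide (excess, THF, 0 °C) to 4 would give racemic 1-[3-geranyl-2-hydroxy-4,6-bis(triisopropylsilyloxy)phenyl]prop-2-yn-1-ol F1. MnO2 oxidation would give 1-[3-geranyl-2-hydroxy-4,6-bis(triisopropylsilyloxy)phenyl]prop-2-yn-1-one F2. Diethylamine (CH2Cl2, rt) should close F2 by conjugate addition, 6-endo attack of the phenol and loss of the amine to 8-geranyl-5,7-bis(triisopropylsilyloxy)-4H-chromen-4-one F3. Enantioselective conjugate addition of commercial [4-(tert-butyldimethylsilyloxy)phenyl]boronic acid F4, catalysed by [Rh(OH)(cod)]2 with a chiral bisphosphine in aqueous solvent at room temperature (a documented route from chromones to 2-arylchroman-4-ones), would give (2S)-2-[4-(tert-butyldimethylsilyloxy)phenyl]-8-geranyl-5,7-bis(triisopropylsilyloxy)chroman-4-one F5. F5 would be desilylated under the conditions of step 9 to 14.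

Step 1. O-alkylation and a second C-alkylation may outrun mono-C-alkylation, and separation from unreacted 1 may be laborious. The fallback sets out from 1 and 2, comes back at 4 and thereby also bypasses step 2 and its regiochemical question. Bis-silylation of the symmetric 1 (TIPSCl, imidazole, DMF) would give 2-hydroxy-4,6-bis(triisopropylsilyloxy)benzaldehyde F6. Iodination with N-iodosuccinimide ortho to the free hydroxyl would give 2-hydroxy-3-iodo-4,6-bis(triisopropylsilyloxy)benzaldehyde F7; the other ring CH lies between two bulky silyloxy groups and is shielded. Stille coupling of F7 with tributyl(geranyl)stannane F8 (made from 2 and Bu3SnLi), using Pd2(dba)3 and tri(2-furyl)phosphine in DMF, would give 4. The aryl–geranyl bond is then made by cross-coupling instead of phenoxide alkylation.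

Step 5. The aroyl group may move from the phenol oxygen to the benzylic copper alkoxide before it is silylated, or the doubly ortho-substituted, electron-rich aldehyde may be reduced too slowly. The fallback sets out from 4 and comes back at 9, reducing the aldehyde before any aroyl group is present. NaBH4 (MeOH–THF, 0 °C) would convert 4 into 2-geranyl-6-(hydroxymethyl)-3,5-bis(triisopropylsilyloxy)phenol F9, which is handled cold and neutral because it is a quinone methide precursor. Chlorodimethylphenylsilane and imidazole at −20 °C should silylate the primary hydroxyl to 2-[(dimethylphenylsilyloxy)methyl]-6-geranyl-3,5-bis(triisopropylsilyloxy)phenol F10; any aryl silyl ether formed at the hindered phenol is lost on bicarbonate work-up. Steglich esterification of F10 with 7, as in step 4, would give 9.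

Step 6. Methylenation of the hindered aryl ester may be incomplete at a temperature at which the labile benzylic silyl ether begins to be lost (followed by acyl shift), or a silyl group may migrate from the ring oxygen to the benzylic oxygen during methanolysis. The fallback sets out from 8 and comes back at 12, masking the aldehyde at its own oxidation level. Aprotic acetalisation of 8 (methoxytrimethylsilane, catalytic trimethylsilyl triflate, CH2Cl2, −78 °C; no hemiacetal hydroxyl that could take the aroyl group) would give 2-(dimethoxymethyl)-6-geranyl-3,5-bis(triisopropylsilyloxy)phenyl 4-(triisopropylsilyloxy)benzoate F11. Cp2TiMe2 would give 1-(dimethoxymethyl)-3-geranyl-4,6-bis(triisopropylsilyloxy)-2-{1-[4-(triisopropylsilyloxy)phenyl]vinyloxy}benzene F12. Hydrolysis in a water-rich acetate buffer at 0 °C would give 12. This stays the second choice because the hydrolysis passes through the oxocarbenium ion that the enol ether can trap.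

## Further compounds

F1 | step 8 | 1-[3-geranyl-2-hydroxy-4,6-bis(triisopropylsilyloxy)phenyl]prop-2-yn-1-ol (racemic) | CC(C)=CCC/C(C)=C/Cc1c(O[Si](C(C)C)(C(C)C)C(C)C)cc(O[Si](C(C)C)(C(C)C)C(C)C)c(C(O)C#C)c1O
F2 | step 8 | 1-[3-geranyl-2-hydroxy-4,6-bis(triisopropylsilyloxy)phenyl]prop-2-yn-1-one | CC(C)=CCC/C(C)=C/Cc1c(O[Si](C(C)C)(C(C)C)C(C)C)cc(O[Si](C(C)C)(C(C)C)C(C)C)c(C(=O)C#C)c1O
F3 | step 8 | 8-geranyl-5,7-bis(triisopropylsilyloxy)-4H-chromen-4-one | CC(C)=CCC/C(C)=C/Cc1c(O[Si](C(C)C)(C(C)C)C(C)C)cc(O[Si](C(C)C)(C(C)C)C(C)C)c2c1OC=CC2=O
F4 | step 8 | [4-(tert-butyldimethylsilyloxy)phenyl]boronic acid | OB(O)c1ccc(O[Si](C)(C)C(C)(C)C)cc1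
F5 | step 8 | (2S)-2-[4-(tert-butyldimethylsilyloxy)phenyl]-8-geranyl-5,7-bis(triisopropylsilyloxy)chroman-4-one | CC(C)=CCC/C(C)=C/Cc1c(O[Si](C(C)C)(C(C)C)C(C)C)cc(O[Si](C(C)C)(C(C)C)C(C)C)c2c1O[C@H](c1ccc(O[Si](C)(C)C(C)(C)C)cc1)CC2=O
F6 | step 1 | 2-hydroxy-4,6-bis(triisopropylsilyloxy)benzaldehyde | O=Cc1c(O)cc(O[Si](C(C)C)(C(C)C)C(C)C)cc1O[Si](C(C)C)(C(C)C)C(C)C
F7 | step 1 | 2-hydroxy-3-iodo-4,6-bis(triisopropylsilyloxy)benzaldehyde | O=Cc1c(O)c(I)c(O[Si](C(C)C)(C(C)C)C(C)C)cc1O[Si](C(C)C)(C(C)C)C(C)C
F8 | step 1 | tributyl(geranyl)stannane | CC(C)=CCC/C(C)=C/C[Sn](CCCC)(CCCC)CCCC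
F9 | step 5 | 2-geranyl-6-(hydroxymethyl)-3,5-bis(triisopropylsilyloxy)phenol | CC(C)=CCC/C(C)=C/Cc1c(O[Si](C(C)C)(C(C)C)C(C)C)cc(O[Si](C(C)C)(C(C)C)C(C)C)c(CO)c1O
F10 | step 5 | 2-[(dimethylphenylsilyloxy)methyl]-6-geranyl-3,5-bis(triisopropylsilyloxy)phenol | CC(C)=CCC/C(C)=C/Cc1c(O[Si](C(C)C)(C(C)C)C(C)C)cc(O[Si](C(C)C)(C(C)C)C(C)C)c(CO[Si](C)(C)c2ccccc2)c1O
F11 | step 6 | 2-(dimethoxymethyl)-6-geranyl-3,5-bis(triisopropylsilyloxy)phenyl 4-(triisopropylsilyloxy)benzoate | CC(C)=CCC/C(C)=C/Cc1c(O[Si](C(C)C)(C(C)C)C(C)C)cc(O[Si](C(C)C)(C(C)C)C(C)C)c(C(OC)OC)c1OC(=O)c1ccc(O[Si](C(C)C)(C(C)C)C(C)C)cc1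
F12 | step 6 | 1-(dimethoxymethyl)-3-geranyl-4,6-bis(triisopropylsilyloxy)-2-{1-[4-(triisopropylsilyloxy)phenyl]vinyloxy}benzene | CC(C)=CCC/C(C)=C/Cc1c(O[Si](C(C)C)(C(C)C)C(C)C)cc(O[Si](C(C)C)(C(C)C)C(C)C)c(C(OC)OC)c1OC(=C)c1ccc(O[Si](C(C)C)(C(C)C)C(C)C)cc1
A1 | alternative 1 | (3R)-3-(tert-butyldimethylsilyloxy)-1-[3-geranyl-2-hydroxy-4,6-bis(methoxymethoxy)phenyl]-3-[4-(methoxymethoxy)phenyl]propan-1-one | CC(C)=CCC/C(C)=C/Cc1c(OCOC)cc(OCOC)c(C(=O)C[C@@H](O[Si](C)(C)C(C)(C)C)c2ccc(OCOC)cc2)c1O
A2 | alternative 1 | (3R)-3-(tert-butyldimethylsilyloxy)-3-[4-(methoxymethoxy)phenyl]propanoic acid | O=C(O)C[C@@H](O[Si](C)(C)C(C)(C)C)c1ccc(OCOC)cc1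
A3 | alternative 1 | 2-geranyl-3,5-bis(methoxymethoxy)-6-(trimethylsilyl)phenyl trifluoromethanesulfonate | CC(C)=CCC/C(C)=C/Cc1c(OCOC)cc(OCOC)c([Si](C)(C)C)c1OS(=O)(=O)C(F)(F)F
A4 | alternative 1 | (2S)-8-geranyl-5,7-bis(methoxymethoxy)-2-[4-(methoxymethoxy)phenyl]chroman-4-one | CC(C)=CCC/C(C)=C/Cc1c(OCOC)cc(OCOC)c2c1O[C@H](c1ccc(OCOC)cc1)CC2=O
A5 | alternative 2 | 8-geranyl-5,7-bis(methoxymethoxy)-2-[4-(methoxymethoxy)phenyl]chromen-4-one | CC(C)=CCC/C(C)=C/Cc1c(OCOC)cc(OCOC)c2c1OC(c1ccc(OCOC)cc1)=CC2=O
A6 | alternative 2 | 2-geranyl-6-iodo-3,5-bis(methoxymethoxy)phenol | CC(C)=CCC/C(C)=C/Cc1c(OCOC)cc(OCOC)c(I)c1O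
A7 | alternative 2 | 1-ethynyl-4-(methoxymethoxy)benzene | C#Cc1ccc(OCOC)cc1
A8 | alternative 3 | (2S)-5,7-bis(tert-butyldimethylsilyloxy)-2-[4-(tert-butyldimethylsilyloxy)phenyl]-8-geranylchroman-4-one | CC(C)=CCC/C(C)=C/Cc1c(O[Si](C)(C)C(C)(C)C)cc(O[Si](C)(C)C(C)(C)C)c2c1O[C@H](c1ccc(O[Si](C)(C)C(C)(C)C)cc1)CC2=O
A9 | alternative 3 | 2-diazo-1-[2-{[4-(tert-butyldimethylsilyloxy)phenyl]methoxy}-4,6-bis(tert-butyldimethylsilyloxy)-3-geranylphenyl]ethan-1-one | CC(C)=CCC/C(C)=C/Cc1c(O[Si](C)(C)C(C)(C)C)cc(O[Si](C)(C)C(C)(C)C)c(C(=O)C=[N+]=[N-])c1OCc1ccc(O[Si](C)(C)C(C)(C)C)cc1
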